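The plan cuts the three ring-carbon-to-carbonyl bonds of the butyryl ketones last. One threefold Friedel–Crafts C-butyrylation converts the acyl-free, doubly methylene-bridged core 17 into the target. It exploits the fact that the gem-dimethyl dienone ring A, the central phloroglucinol ring B and the methylphloroglucinol ring C of 17 each keep exactly one ring C–H (C2 of ring A, the lone aromatic CH of B and of C), flanked by two oxygen-bearing carbons. Core 17 is built from monomers whose future acyl carbons are blocked as benzyl esters, joined by two Mannich-base couplings and unmasked by neutral hydrogenolysis–decarboxylation, so that hot alkali never meets the exchange-prone CH2 bridges.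

Key step: step 10

Remark on the chemistry: the target has no stereocentre (the only sp3 ring carbon carries two methyl groups), so it is achiral and needs no enantiocontrol. All enolised trione rings are drawn in the tautomer of the target SMILES.

Step 1
Reactants: 1 2,4,6-trihydroxybenzoic acid (commercial monohydrate); 2 benzyl bromide
Product: 3 benzyl 2,4,6-trihydroxybenzoate
Conditions: BnBr, NaHCO3, DMF, rt
Reagents that add atoms: benzyl bromide 2, BrCc1ccccc1
Why: Chemoselective SN2 O-alkylation of the carboxylate (ester formation), in which hydrogencarbonate ionises only the carboxylic acid so that the three phenols stay free, while room temperature avoids decarboxylation of 1.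

Step 2
Reactants: 3 benzyl 2,4,6-trihydroxybenzoate; 4 iodomethane
Product: 5 benzyl 2,4-dihydroxy-5,5-dimethyl-6-oxocyclohexa-1,3-diene-1-carboxylate (filicinic acid with a CO2Bn group on one of its two ring CH carbons)
Conditions: MeI (2.2 equiv), BnONa (1 M in BnOH), 0 °C → rt
Reagents that add atoms: iodomethane 4, CI
Why: Alkoxide-mediated dearomatising C-methylation of a phloroglucinol derivative (twofold C-alkylation at one ring carbon) should install the geminal dimethyl group, the protic medium favouring C- over O-alkylation and the benzyloxide/benzyl alcohol pair making any ester exchange degenerate.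

Step 3
Reactants: 5 benzyl 2,4-dihydroxy-5,5-dimethyl-6-oxocyclohexa-1,3-diene-1-carboxylate; 6 formaldehyde; 7 dimethylamine
Product: 8 benzyl 3-[(dimethylamino)methyl]-2,4-dihydroxy-5,5-dimethyl-6-oxocyclohexa-1,3-diene-1-carboxylate (Mannich base, an inner salt in practice)
Conditions: 37% aq. CH2O premixed with excess 40% aq. Me2NH, EtOH, 0 °C → rt
Reagents that add atoms: formaldehyde 6, C=O; dimethylamine 7, CNC
Why: Mannich aminomethylation at the only remaining enolic ring C–H of 5, where adding 5 to the cold premixed amine/formaldehyde should suppress methylene-bis-dimer formation and the inner-salt product should precipitate.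

Step 4
Reactants: 9 2-methylbenzene-1,3,5-triol (2-methylphloroglucinol); 10 potassium hydrogencarbonate
Product: 11 2,4,6-trihydroxy-3-methylbenzoic acid
Conditions: KHCO3 (excess), H2O, 55 °C, closed vessel; then cold 2 M HCl, 0 °C
Reagents that add atoms: potassium hydrogencarbonate 10, [K+].OC([O-])=O
Why: Kolbe–Schmitt carboxylation of an electron-rich phenol under mild aqueous hydrogencarbonate conditions, in which the two free ring carbons of 9 are equivalent and the first carboxylate deactivates the ring against a second one.

Step 5
Reactants: 11 2,4,6-trihydroxy-3-methylbenzoic acid; 2 benzyl bromide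
Product: 12 benzyl 2,4,6-trihydroxy-3-methylbenzoate
Conditions: BnBr, NaHCO3, DMF, rt
Reagents that add atoms: benzyl bromide 2, BrCc1ccccc1
Why: Chemoselective SN2 O-alkylation of the carboxylate as in step 1, run at room temperature so that the decarboxylation-prone acid 11 is trapped as its ester before it can lose CO2.

Step 6
Reactants: 12 benzyl 2,4,6-trihydroxy-3-methylbenzoate; 6 formaldehyde; 7 dimethylamine
Product: 13 benzyl 3-[(dimethylamino)methyl]-2,4,6-trihydroxy-5-methylbenzoate
Conditions: 37% aq. CH2O premixed with excess 40% aq. Me2NH, EtOH, 0 °C → rt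
Reagents that add atoms: formaldehyde 6, C=O; dimethylamine 7, CNC
Why: Mannich aminomethylation of a phloroglucinol at its single unsubstituted ring carbon, so that only one regioisomer and no bis-Mannich base can form.

Step 7
Reactants: 13 benzyl 3-[(dimethylamino)methyl]-2,4,6-trihydroxy-5-methylbenzoate; 3 benzyl 2,4,6-trihydroxybenzoate (3 equiv, excess recovered)
Product: 14 benzyl 3-{[3-(benzyloxycarbonyl)-2,4,6-trihydroxyphenyl]methyl}-2,4,6-trihydroxy-5-methylbenzoate (B–CH2–C dimer; ring B keeps one free CH)
Conditions: 1,4-dioxane, 90 °C, Ar sweep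
Reagents that add atoms: none
Why: Thermal loss of dimethylamine from the phenolic Mannich base 13 should give an ortho-quinone methide that is captured at a free ring carbon of 3 (Friedel–Crafts-type conjugate addition), while 13 has no free ring carbon and cannot self-condense and the excess of 3 limits the reaction to monoalkylation.

Step 8
Reactants: 14 B–CH2–C dimer; 8 Mannich base of the blocked filicinic ester
Product: 15 tribenzyl triester of the bridged trimer (ring A: benzyl 2,4-dihydroxy-5,5-dimethyl-6-oxocyclohexa-1,3-diene-1-carboxylate joined through C3 by CH2 to ring B; ring B: benzyl 2,4,6-trihydroxybenzoate bearing the two CH2 bridges at C3 and C5; ring C: benzyl 2,4,6-trihydroxy-3-methylbenzoate joined through C5)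
Conditions: 1,4-dioxane, 60 °C, Ar sweep
Reagents that add atoms: none
Why: Retro-Mannich loss of dimethylamine from 8 should unveil the exocyclic methylene trione, a strong Michael acceptor, which the single free ring carbon of ring B in 14 attacks (Michael/Friedel–Crafts alkylation), so that with one reactive site per partner only the A–CH2–B bond can form.

Step 9
Reactants: 15 tribenzyl triester of the bridged trimer
Product: 17 3,5-dihydroxy-6,6-dimethyl-4-({2,4,6-trihydroxy-3-[(2,4,6-trihydroxy-3-methylphenyl)methyl]phenyl}methyl)cyclohexa-2,4-dien-1-one (acyl-free core, used at once under argon), via tricarboxylic acid 16 (not isolated)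
Conditions: H2 (1 atm), 10% Pd/C, THF–MeOH, rt; filter under Ar; then degassed H2O–THF, 60 °C
Reagents that add atoms: none
Why: Hydrogenolysis of the three benzyl esters under neutral conditions followed by thermal decarboxylation of the 2,4,6-trihydroxybenzoic acids and of the vinylogous β-keto acid on ring A, all of which lose CO2 readily, should unmask the three ring C–H positions without the alkali that would set off bridge exchange.

Step 10
Reactants: 17 acyl-free core; 18 butanoyl chloride (3.3 equiv)
Product: 19 2-butanoyl-4-({3-butanoyl-5-[(3-butanoyl-2,4,6-trihydroxy-5-methylphenyl)methyl]-2,4,6-trihydroxyphenyl}methyl)-3,5-dihydroxy-6,6-dimethylcyclohexa-2,4-dien-1-one (target CNP0086105.0)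
Conditions: AlCl3, PhNO2–CH2Cl2, 0 °C → rt; then ice-cold 1 M HCl
Reagents that add atoms: butanoyl chloride 18, CCCC(Cl)=O
Why: AlCl3 turns butanoyl chloride into an acylium-type electrophile (any O-butyrate formed first is moved to carbon by the same Lewis acid, Fries-type), which attacks the one C–H carbon of each ring, namely C2 of the enolised trione ring A and the lone aromatic CH of rings B and C, and loss of a proton restores the enol or phenol. The closest known reaction type is the Friedel–Crafts C-acylation of phloroglucinol, C-methylphloroglucinol and filicinic acid with acyl chlorides and AlCl3. No ring is closed and no stereocentre is formed. The step needs C- over O-acylation, which the Lewis acid and the chelated ortho-hydroxy (or enol) ketone products should secure, and it needs site control, which follows from the single unsubstituted nucleophilic carbon per ring and from the deactivation of each ring by its new ketone. It must also outrun acid-induced cleavage and recombination of the two CH2 bridges, for which low temperature, aluminium phenoxide formation (lowering ring basicity towards ipso-protonation) and a short reaction time are relied on.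

Compound list
1 | 2,4,6-trihydroxybenzoic acid | O=C(O)c1c(O)cc(O)cc1O | starting material
2 | benzyl bromide | BrCc1ccccc1 | starting material
3 | benzyl 2,4,6-trihydroxybenzoate | O=C(OCc1ccccc1)c1c(O)cc(O)cc1O | intermediate
4 | iodomethane | CI | starting material
5 | benzyl 2,4-dihydroxy-5,5-dimethyl-6-oxocyclohexa-1,3-diene-1-carboxylate | O=C(OCc1ccccc1)C1=C(O)C=C(O)C(C)(C)C1=O | intermediate
6 | formaldehyde | C=O | starting material
7 | dimethylamine | CNC | starting material
8 | benzyl 3-[(dimethylamino)methyl]-2,4-dihydroxy-5,5-dimethyl-6-oxocyclohexa-1,3-diene-1-carboxylate | CN(C)CC1=C(O)C(C)(C)C(=O)C(C(=O)OCc2ccccc2)=C1O | intermediate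
9 | 2-methylbenzene-1,3,5-triol (2-methylphloroglucinol) | Cc1c(O)cc(O)cc1O | starting material
10 | potassium hydrogencarbonate | [K+].OC([O-])=O | starting material
11 | 2,4,6-trihydroxy-3-methylbenzoic acid | Cc1c(O)cc(O)c(C(=O)O)c1O | intermediate
12 | benzyl 2,4,6-trihydroxy-3-methylbenzoate | Cc1c(O)cc(O)c(C(=O)OCc2ccccc2)c1O | intermediate
13 | benzyl 3-[(dimethylamino)methyl]-2,4,6-trihydroxy-5-methylbenzoate | CN(C)Cc1c(O)c(C)c(O)c(C(=O)OCc2ccccc2)c1O | intermediate
14 | benzyl 3-{[3-(benzyloxycarbonyl)-2,4,6-trihydroxyphenyl]methyl}-2,4,6-trihydroxy-5-methylbenzoate | Cc1c(O)c(C(=O)OCc2ccccc2)c(O)c(Cc3c(O)cc(O)c(C(=O)OCc4ccccc4)c3O)c1O | intermediate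
15 | tribenzyl triester of the bridged trimer (CO2Bn at each future acyl carbon of rings A, B and C) | CC1(C)C(=O)C(C(=O)OCc2ccccc2)=C(O)C(Cc3c(O)c(Cc4c(O)c(C)c(O)c(C(=O)OCc5ccccc5)c4O)c(O)c(C(=O)OCc6ccccc6)c3O)=C1O | intermediate
16 | tricarboxylic acid of the bridged trimer (CO2H at each future acyl carbon) | CC1(C)C(=O)C(C(=O)O)=C(O)C(Cc2c(O)c(Cc3c(O)c(C)c(O)c(C(=O)O)c3O)c(O)c(C(=O)O)c2O)=C1O | intermediate (not isolated)
17 | 3,5-dihydroxy-6,6-dimethyl-4-({2,4,6-trihydroxy-3-[(2,4,6-trihydroxy-3-methylphenyl)methyl]phenyl}methyl)cyclohexa-2,4-dien-1-one (acyl-free core) | CC1(C)C(=O)C=C(O)C(Cc2c(O)c(Cc3c(O)cc(O)c(C)c3O)c(O)cc2O)=C1O | intermediate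
18 | butanoyl chloride | CCCC(Cl)=O | starting material
19 | 2-butanoyl-4-({3-butanoyl-5-[(3-butanoyl-2,4,6-trihydroxy-5-methylphenyl)methyl]-2,4,6-trihydroxyphenyl}methyl)-3,5-dihydroxy-6,6-dimethylcyclohexa-2,4-dien-1-one | CCCC(=O)C1=C(O)C(Cc2c(O)c(Cc3c(O)c(C)c(O)c(C(=O)CCC)c3O)c(O)c(C(=O)CCC)c2O)=C(O)C(C)(C)C1=O | target

Total step count: 10. Longest linear sequence: 7 steps (steps 4 to 10, from 9).

Steps most likely to fail

Step 10. Lewis-acid- and HCl-induced fragmentation and recombination of the methylene bridges may compete with acylation, and the reaction may stall at partly acylated or O-acylated stages. The fallback gives up late-stage acylation and puts the butyryl groups on before the bridges; it sets out from 9, 18 and 1 and rejoins the route at 19. Compound 9 is C-acylated with 18 (AlCl3, PhNO2) to 1-(2,4,6-trihydroxy-3-methylphenyl)butan-1-one F1. Compound 1 is decarboxylated in boiling water to benzene-1,3,5-triol F2 (also an article of commerce), which is acylated with 18 in the same way to 1-(2,4,6-trihydroxyphenyl)butan-1-one F3. Part of F3 is gem-dimethylated with 4 (NaOMe, MeOH) to 2-butanoyl-3,5-dihydroxy-6,6-dimethylcyclohexa-2,4-dien-1-one F4. F1 is aminomethylated with 6 and 7 to 1-{3-[(dimethylamino)methyl]-2,4,6-trihydroxy-5-methylphenyl}butan-1-one F5, which on warming alkylates an excess of F3 to 1-{3-[(3-butanoyl-2,4,6-trihydroxy-5-methylphenyl)methyl]-2,4,6-trihydroxyphenyl}butan-1-one F6. F4 is aminomethylated with 6 and 7 to 2-butanoyl-4-[(dimethylamino)methyl]-3,5-dihydroxy-6,6-dimethylcyclohexa-2,4-dien-1-one F7, and warming F7 with F6 should give 19 directly.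

Step 8. The retro-Mannich/Michael manifold is reversible, so the bridge already present in 14 may exchange under the warm, amine-releasing conditions, or the hindered, ester-deactivated ring B carbon may add too slowly and let the methylene trione oligomerise. The fallback reverses the roles of the partners; it sets out from 14 and rejoins the route at 15. Compound 14 is aminomethylated at its only free ring carbon with 6 and 7 to benzyl 3-{[3-(benzyloxycarbonyl)-5-[(dimethylamino)methyl]-2,4,6-trihydroxyphenyl]methyl}-2,4,6-trihydroxy-5-methylbenzoate F8. F8 is then warmed in dioxane with the blocked filicinic ester 5, whose acidic enol carbon should trap the quinone methide from F8 to give 15.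

Step 2. The twofold C-methylation may not stop cleanly at the 5,5-dimethyl stage in benzyl alcohol, with O-methylation and consumption of iodomethane by benzyloxide eroding throughput. The fallback separates the methylation from the introduction of the benzyl group; it sets out from 1 and rejoins the route at 5. Compound 1 is esterified with 4 (NaHCO3, DMF) to methyl 2,4,6-trihydroxybenzoate F9, which is gem-dimethylated with 4 under the long-established methoxide conditions (NaOMe, MeOH) to methyl 2,4-dihydroxy-5,5-dimethyl-6-oxocyclohexa-1,3-diene-1-carboxylate F10. Heating F10 with benzyl alcohol in toluene while distilling off methanol (thermal β-keto ester exchange through an acylketene) should give 5.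

Further compounds
F1 | step 10 | 1-(2,4,6-trihydroxy-3-methylphenyl)butan-1-one | CCCC(=O)c1c(O)cc(O)c(C)c1O
F2 | step 10 | benzene-1,3,5-triol | Oc1cc(O)cc(O)c1
F3 | step 10 | 1-(2,4,6-trihydroxyphenyl)butan-1-one | CCCC(=O)c1c(O)cc(O)cc1O
F4 | step 10 | 2-butanoyl-3,5-dihydroxy-6,6-dimethylcyclohexa-2,4-dien-1-one | CCCC(=O)C1=C(O)C=C(O)C(C)(C)C1=O
F5 | step 10 | 1-{3-[(dimethylamino)methyl]-2,4,6-trihydroxy-5-methylphenyl}butan-1-one | CCCC(=O)c1c(O)c(C)c(O)c(CN(C)C)c1O
F6 | step 10 | 1-{3-[(3-butanoyl-2,4,6-trihydroxy-5-methylphenyl)methyl]-2,4,6-trihydroxyphenyl}butan-1-one | CCCC(=O)c1c(O)cc(O)c(Cc2c(O)c(C)c(O)c(C(=O)CCC)c2O)c1O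
F7 | step 10 | 2-butanoyl-4-[(dimethylamino)methyl]-3,5-dihydroxy-6,6-dimethylcyclohexa-2,4-dien-1-one | CCCC(=O)C1=C(O)C(CN(C)C)=C(O)C(C)(C)C1=O
F8 | step 8 | benzyl 3-{[3-(benzyloxycarbonyl)-5-[(dimethylamino)methyl]-2,4,6-trihydroxyphenyl]methyl}-2,4,6-trihydroxy-5-methylbenzoate | Cc1c(O)c(C(=O)OCc2ccccc2)c(O)c(Cc3c(O)c(CN(C)C)c(O)c(C(=O)OCc4ccccc4)c3O)c1O
F9 | step 2 | methyl 2,4,6-trihydroxybenzoate | COC(=O)c1c(O)cc(O)cc1O
F10 | step 2 | methyl 2,4-dihydroxy-5,5-dimethyl-6-oxocyclohexa-1,3-diene-1-carboxylate | COC(=O)C1=C(O)C=C(O)C(C)(C)C1=O
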